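**Retrosynthetic overview**

1. Numbering used throughout: C1 = methyl-bearing ring-fusion carbon, C2, C3 = ring CH2, C4 = isopropyl carbinol, C5 = ring-fusion CH, C6 = ester carbon, C7=C8(Me), C9 = secondary carbinol, C10 = CH2. The ester is made last from diol 20; the C6 hydroxyl comes from a hydroxyl-directed reduction of a C6 ketone, and the C9 hydroxyl from singlet-oxygen oxygenation of the silyl dienol ether of enone 14.
2. Key disconnection: the ring-fusion bond C1–C5. C5 lies next to the oxygen-bearing C6 and carries the quaternary C1, so C1–C5–C6(=O) is the retron of a pinacol-type 1,2-shift. Moving C1 back from C5 to C6 turns the cyclopentane (C1–C5) into a cyclohexane A and the cycloheptane into a cyclohexane B: a cis-decalin triol monomesylate 12.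
3. 12 comes from hydroxyl-directed osmylation of allylic alcohol 10, which comes from isopropyl addition to octalone 9; 9 comes from 1,6-methylation of the dienone of the Robinson-annulation octalone 7 (2-methylcyclohexanone, methyl vinyl ketone, (R)-1-phenylethylamine as chiral auxiliary).
4. Ring order: cyclohexane B (starting material), cyclohexene A (step 3), then both rings of the target in one operation in step 9 (six to five and six to seven).

Key step: step 9

Remark: the C8 methyl stereocentre made in step 5 is temporary (it becomes trigonal in step 10). Compounds 9–13 are drawn as the expected major epimer, and either epimer serves.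

**Step 1**
Reactants: 1 2-methylcyclohexanone; 2 (R)-1-phenylethylamine
Product: 3 N-[(1R)-1-phenylethyl]-2-methylcyclohexan-1-imine
Conditions: toluene, TsOH (cat.), reflux, Dean–Stark trap
Reagents that add atoms: none
Why: Acid-catalysed imine condensation with azeotropic removal of water; the α-stereocentre of the ketone is labile through the imine–enamine equilibrium, so the racemic ketone can be used.

**Step 2**
Reactants: 3 N-[(1R)-1-phenylethyl]-2-methylcyclohexan-1-imine; 4 methyl vinyl ketone
Product: 6 (2S)-2-methyl-2-(3-oxobutyl)cyclohexan-1-one, via adduct imine 5 (not isolated)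
Conditions: THF, rt; then aq. AcOH (20%), rt
Reagents that add atoms: water, O
Why: Deracemizing Michael addition of the more substituted secondary enamine tautomer of the chiral imine to the enone (aza-ene-like, chair-like transition state), in which the (R)-1-phenylethyl group shields one enamine face so that quaternary C1 should form with S configuration; aqueous acid then hydrolyses the imine.

**Step 3**
Reactants: 6 (2S)-2-methyl-2-(3-oxobutyl)cyclohexan-1-one
Product: 7 (4aS)-4a-methyl-4,4a,5,6,7,8-hexahydronaphthalen-2(3H)-one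
Conditions: NaOMe, MeOH, 60 °C
Reagents that add atoms: none
Why: Intramolecular aldol condensation (second half of a Robinson annulation) closes ring A as the conjugated enone and leaves the quaternary centre untouched.

**Step 4**
Reactants: 7 (4aS)-4a-methyl-4,4a,5,6,7,8-hexahydronaphthalen-2(3H)-one
Product: 8 (4aS)-4a-methyl-4,4a,5,6-tetrahydronaphthalen-2(3H)-one
Conditions: chloranil, t-BuOH, reflux
Reagents that add atoms: none
Why: Quinone dehydrogenation through the extended dienol with hydride abstraction from the δ-carbon, the classical conversion of a ring-fused enone into its linear dienone.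

**Step 5**
Reactants: 8 (4aS)-4a-methyl-4,4a,5,6-tetrahydronaphthalen-2(3H)-one
Product: 9 (4aS,7S)-4a,7-dimethyl-4,4a,5,6,7,8-hexahydronaphthalen-2(3H)-one
Conditions: MeMgBr, CuBr·SMe2 (cat.), THF, −30 °C; then aq. HCl, rt
Reagents that add atoms: methylmagnesium bromide, C[Mg]Br
Why: Copper-catalysed 1,6-conjugate addition of the Grignard reagent to the linear dienone with axial attack anti to the angular methyl group, followed by acid-mediated return of the double bond into conjugation.

**Step 6**
Reactants: 9 (4aS,7S)-4a,7-dimethyl-4,4a,5,6,7,8-hexahydronaphthalen-2(3H)-one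
Product: 10 (2R,4aS,7S)-4a,7-dimethyl-2-(propan-2-yl)-2,3,4,4a,5,6,7,8-octahydronaphthalen-2-ol
Conditions: i-PrMgCl, CeCl3, THF, −78 to 0 °C
Reagents that add atoms: isopropylmagnesium chloride, CC(C)[Mg]Cl
Why: 1,2-Addition of the weakly basic organocerium reagent to the enone carbonyl from the face opposite to the angular methyl group, which should place the C4 hydroxyl cis to that methyl group as in the target.

**Step 7**
Reactants: 10 (2R,4aS,7S)-4a,7-dimethyl-2-(propan-2-yl)-2,3,4,4a,5,6,7,8-octahydronaphthalen-2-ol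
Product: 11 (1S,2R,4aS,7S,8aR)-4a,7-dimethyl-2-(propan-2-yl)decahydronaphthalene-1,2,8a-triol
Conditions: OsO4 (1.05 equiv), TMEDA, CH2Cl2, −78 °C; then aq. Na2SO3, THF, 60 °C
Reagents that add atoms: osmium tetroxide, O=[Os](=O)(=O)=O
Why: Hydrogen-bond-directed syn dihydroxylation of a cyclic allylic alcohol by the OsO4–TMEDA complex: the C4 hydroxyl delivers osmium to its own face of C5=C6, which should give the all-cis triol with the C6 hydroxyl cis to the angular methyl group (cis-decalin).

**Step 8**
Reactants: 11 (1S,2R,4aS,7S,8aR)-4a,7-dimethyl-2-(propan-2-yl)decahydronaphthalene-1,2,8a-triol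
Product: 12 (1S,2R,4aS,7S,8aR)-2,8a-dihydroxy-4a,7-dimethyl-2-(propan-2-yl)decahydronaphthalen-1-yl methanesulfonate
Conditions: MsCl, pyridine, DMAP (cat.), CH2Cl2, 0 °C
Reagents that add atoms: methanesulfonyl chloride, CS(=O)(=O)Cl
Why: Selective sulfonylation of the only secondary hydroxyl (C5); the two tertiary carbinols should not react under pyridine-buffered conditions.

**Step 9**
Reactants: 12 (1S,2R,4aS,7S,8aR)-2,8a-dihydroxy-4a,7-dimethyl-2-(propan-2-yl)decahydronaphthalen-1-yl methanesulfonate
Product: 13 (3R,3aR,6S,8aS)-3-hydroxy-6,8a-dimethyl-3-(propan-2-yl)octahydroazulen-4(1H)-one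
Conditions: Et3Al (3 equiv), CH2Cl2, −78 to 0 °C; Rochelle salt work-up
Reagents that add atoms: none
Why: The aluminium alkoxide at the C6 carbinol pushes while aluminium pulls on the C5 mesylate, and the C6–C1 bond, antiperiplanar to the equatorial C5–O bond in the chair of ring A, migrates from C6 to C5 as the mesylate leaves, so that C6 becomes the ketone; this is the organoaluminium-promoted pinacol-type (semipinacol) rearrangement of a 2-hydroxy mesylate, the same 1,2-shift that turns hydronaphthalene diol monosulfonates into hydroazulenones. The cyclopentane (C1–C2–C3–C4–C5) is closed by ring contraction of cyclohexane A, with C6 pushed out of that ring, and the cycloheptanone is closed by one-carbon ring expansion of cyclohexane B, with C5 inserted between C6 and C1. The only new stereocentre, C5, is set by inversion at the mesylate carbon, which should put H5 trans to the angular methyl group; C1 migrates with retention and C4 is untouched. The step needs C1 to migrate and not C3 (from the C4 carbinol), C7 or an oxygen: the all-cis arrangement keeps both carbinol C–O bonds gauche to the mesylate so no epoxide can form, only the ring bonds C6–C1 and C4–C3 are antiperiplanar to the leaving group, and of these the fully substituted C1 has the much higher migratory aptitude. The Lewis-acidic, non-basic medium avoids retro-aldol cleavage of the tertiary β-hydroxy ketone that is formed.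

**Step 10**
Reactants: 13 (3R,3aR,6S,8aS)-3-hydroxy-6,8a-dimethyl-3-(propan-2-yl)octahydroazulen-4(1H)-one
Product: 14 (3R,3aR,8aS)-3-hydroxy-6,8a-dimethyl-3-(propan-2-yl)-2,3,3a,7,8,8a-hexahydroazulen-4(1H)-one
Conditions: IBX, 4-methoxypyridine N-oxide, DMSO, rt
Reagents that add atoms: none
Why: IBX dehydrogenation of the ketone to the enone; only the C7–C8 side can be desaturated because the carbons β to the carbonyl on the other side (C4 and C1) are quaternary.

**Step 11**
Reactants: 14 (3R,3aR,8aS)-3-hydroxy-6,8a-dimethyl-3-(propan-2-yl)-2,3,3a,7,8,8a-hexahydroazulen-4(1H)-one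
Product: 15 bis(trimethylsilyl) derivative of 14 (4-trimethylsilyloxy-4,6-diene with the C3 hydroxyl as trimethylsilyl ether)
Conditions: TMSOTf, Et3N, CH2Cl2, 0 °C to rt
Reagents that add atoms: trimethylsilyl trifluoromethanesulfonate, C[Si](C)(C)OS(=O)(=O)C(F)(F)F
Why: Soft enolization with silyl triflate and amine should give the thermodynamically preferred endocyclic silyloxy diene by γ-deprotonation at C9 (the α'-position C5 is a hindered methine), and it silylates the tertiary C4 hydroxyl at the same time.

**Step 12**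
Reactants: 15 bis(trimethylsilyl) derivative of 14
Product: 18 (3R,3aR,7S,8aR)-3,7-dihydroxy-6,8a-dimethyl-3-(propan-2-yl)-2,3,3a,7,8,8a-hexahydroazulen-4(1H)-one, via silyl peroxide 16 (not isolated), via bis-TMS ether 17 (not isolated)
Conditions: O2, hν, tetraphenylporphyrin (cat.), CH2Cl2, −78 °C; then PPh3; then citric acid, MeOH, rt
Reagents that add atoms: oxygen, O=O
Why: Singlet oxygen [4+2] cycloaddition across C6 and C9 of the cisoid silyloxy diene from the face opposite to the angular methyl group and the C4 silyl ether, collapse of the endoperoxide with silyl transfer to the γ-silylperoxy enone, phosphine reduction of the O–O bond and mild methanolysis of the trimethylsilyl ethers, so that the C9 oxygen is delivered anti to the angular methyl group.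

**Step 13**
Reactants: 18 (3R,3aR,7S,8aR)-3,7-dihydroxy-6,8a-dimethyl-3-(propan-2-yl)-2,3,3a,7,8,8a-hexahydroazulen-4(1H)-one
Product: 19 (3R,3aR,7S,8aR)-7-[(tert-butyldimethylsilyl)oxy]-3-hydroxy-6,8a-dimethyl-3-(propan-2-yl)-2,3,3a,7,8,8a-hexahydroazulen-4(1H)-one
Conditions: TBSCl, imidazole, DMF, rt
Reagents that add atoms: tert-butyldimethylsilyl chloride, CC(C)(C)[Si](C)(C)Cl
Why: Silylation of the secondary allylic C9 hydroxyl only; the hindered tertiary C4 hydroxyl stays free to direct the next step.

**Step 14**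
Reactants: 19 (3R,3aR,7S,8aR)-7-[(tert-butyldimethylsilyl)oxy]-3-hydroxy-6,8a-dimethyl-3-(propan-2-yl)-2,3,3a,7,8,8a-hexahydroazulen-4(1H)-one
Product: 20 (3R,3aS,4S,7S,8aR)-7-[(tert-butyldimethylsilyl)oxy]-6,8a-dimethyl-3-(propan-2-yl)-1,2,3,3a,4,7,8,8a-octahydroazulene-3,4-diol
Conditions: Me4NBH(OAc)3, MeCN/AcOH, −30 °C
Reagents that add atoms: none
Why: Evans–Saksena reduction: the triacetoxyborohydride binds the C4 hydroxyl and delivers hydride to the C6 carbonyl from the face of that hydroxyl, which should give the 1,3-anti diol, that is the C6 hydroxyl trans to the C4 hydroxyl and cis to H5 as in the target.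

**Step 15**
Reactants: 21 vanillic acid
Product: 23 4-[(tert-butyldimethylsilyl)oxy]-3-methoxybenzoic acid, via silyl ester 22 (not isolated)
Conditions: TBSCl (2.5 equiv), imidazole, DMF, rt; then AcOH, THF, H2O, rt
Reagents that add atoms: tert-butyldimethylsilyl chloride, CC(C)(C)[Si](C)(C)Cl
Why: Silylation of phenol and carboxylic acid followed by selective hydrolysis of the labile silyl ester leaves the phenol protected.

**Step 16**
Reactants: 20 (3R,3aS,4S,7S,8aR)-7-[(tert-butyldimethylsilyl)oxy]-6,8a-dimethyl-3-(propan-2-yl)-1,2,3,3a,4,7,8,8a-octahydroazulene-3,4-diol; 23 4-[(tert-butyldimethylsilyl)oxy]-3-methoxybenzoic acid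
Product: 25 (3R,3aS,4S,7S,8aR)-7-[(tert-butyldimethylsilyl)oxy]-3-hydroxy-6,8a-dimethyl-3-(propan-2-yl)-1,2,3,3a,4,7,8,8a-octahydroazulen-4-yl 4-[(tert-butyldimethylsilyl)oxy]-3-methoxybenzoate, via mixed anhydride 24 (not isolated)
Conditions: 2,4,6-trichlorobenzoyl chloride, Et3N, THF, rt; then 20, DMAP, toluene, 40 °C
Reagents that add atoms: none
Why: Yamaguchi esterification: the mixed anhydride acylates the secondary allylic C6 hydroxyl under DMAP catalysis with retention at the carbinol, while the tertiary C4 hydroxyl is inert.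

**Step 17**
Reactants: 25 the bis-silylated ester
Product: 26 (3R,3aS,4S,7S,8aR)-3,7-dihydroxy-6,8a-dimethyl-3-(propan-2-yl)-1,2,3,3a,4,7,8,8a-octahydroazulen-4-yl 4-hydroxy-3-methoxybenzoate
Conditions: TBAF, AcOH, THF, 0 °C to rt
Reagents that add atoms: none
Why: Fluoride cleaves the aryl and the secondary alkyl silyl ethers in one operation, and acetic acid buffering should prevent acyl migration of the ester.

**Compound list**

1 | 2-methylcyclohexanone (racemic) | CC1CCCCC1=O | starting material
2 | (R)-1-phenylethylamine | C[C@@H](N)c1ccccc1 | starting material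
3 | N-[(1R)-1-phenylethyl]-2-methylcyclohexan-1-imine (mixture at C2 and C=N) | CC1CCCCC1=N[C@H](C)c1ccccc1 | intermediate
4 | methyl vinyl ketone (but-3-en-2-one) | CC(=O)C=C | starting material
5 | (2S)-2-methyl-2-(3-oxobutyl)-N-[(1R)-1-phenylethyl]cyclohexan-1-imine | CC(=O)CC[C@]1(C)CCCCC1=N[C@H](C)c1ccccc1 | intermediate
6 | (2S)-2-methyl-2-(3-oxobutyl)cyclohexan-1-one | CC(=O)CC[C@]1(C)CCCCC1=O | intermediate
7 | (4aS)-4a-methyl-4,4a,5,6,7,8-hexahydronaphthalen-2(3H)-one | C[C@]12CCC(=O)C=C1CCCC2 | intermediate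
8 | (4aS)-4a-methyl-4,4a,5,6-tetrahydronaphthalen-2(3H)-one | C[C@]12CCC(=O)C=C1C=CCC2 | intermediate
9 | (4aS,7S)-4a,7-dimethyl-4,4a,5,6,7,8-hexahydronaphthalen-2(3H)-one | C[C@]12CCC(=O)C=C1C[C@@H](C)CC2 | intermediate
10 | (2R,4aS,7S)-4a,7-dimethyl-2-(propan-2-yl)-2,3,4,4a,5,6,7,8-octahydronaphthalen-2-ol | C[C@]12CC[C@@](O)(C(C)C)C=C1C[C@@H](C)CC2 | intermediate
11 | (1S,2R,4aS,7S,8aR)-4a,7-dimethyl-2-(propan-2-yl)decahydronaphthalene-1,2,8a-triol | C[C@]12CC[C@@](O)(C(C)C)[C@H](O)[C@@]1(O)C[C@@H](C)CC2 | intermediate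
12 | (1S,2R,4aS,7S,8aR)-2,8a-dihydroxy-4a,7-dimethyl-2-(propan-2-yl)decahydronaphthalen-1-yl methanesulfonate | C[C@]12CC[C@@](O)(C(C)C)[C@H](OS(C)(=O)=O)[C@@]1(O)C[C@@H](C)CC2 | intermediate
13 | (3R,3aR,6S,8aS)-3-hydroxy-6,8a-dimethyl-3-(propan-2-yl)octahydroazulen-4(1H)-one (trans-fused) | O=C1C[C@@H](C)CC[C@@]2(C)CC[C@@](O)(C(C)C)[C@H]12 | intermediate
14 | (3R,3aR,8aS)-3-hydroxy-6,8a-dimethyl-3-(propan-2-yl)-2,3,3a,7,8,8a-hexahydroazulen-4(1H)-one | O=C1C=C(C)CC[C@@]2(C)CC[C@@](O)(C(C)C)[C@H]12 | intermediate
15 | bis(trimethylsilyl) derivative of 14: 4-trimethylsilyloxy-4,6-diene with C3 trimethylsilyl ether, configuration as in 14 | C[Si](C)(C)OC1=CC(C)=CC[C@@]2(C)CC[C@@](O[Si](C)(C)C)(C(C)C)[C@H]12 | intermediate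
16 | 7-(trimethylsilylperoxy) enone with C3 trimethylsilyl ether, configuration as in 18 | O=C1C=C(C)[C@@H](OO[Si](C)(C)C)C[C@@]2(C)CC[C@@](O[Si](C)(C)C)(C(C)C)[C@H]12 | intermediate
17 | 3,7-bis(trimethylsilyl) ether of 18 | O=C1C=C(C)[C@@H](O[Si](C)(C)C)C[C@@]2(C)CC[C@@](O[Si](C)(C)C)(C(C)C)[C@H]12 | intermediate
18 | (3R,3aR,7S,8aR)-3,7-dihydroxy-6,8a-dimethyl-3-(propan-2-yl)-2,3,3a,7,8,8a-hexahydroazulen-4(1H)-one | O=C1C=C(C)[C@@H](O)C[C@@]2(C)CC[C@@](O)(C(C)C)[C@H]12 | intermediate
19 | (3R,3aR,7S,8aR)-7-[(tert-butyldimethylsilyl)oxy]-3-hydroxy-6,8a-dimethyl-3-(propan-2-yl)-2,3,3a,7,8,8a-hexahydroazulen-4(1H)-one | O=C1C=C(C)[C@@H](O[Si](C)(C)C(C)(C)C)C[C@@]2(C)CC[C@@](O)(C(C)C)[C@H]12 | intermediate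
20 | (3R,3aS,4S,7S,8aR)-7-[(tert-butyldimethylsilyl)oxy]-6,8a-dimethyl-3-(propan-2-yl)-1,2,3,3a,4,7,8,8a-octahydroazulene-3,4-diol | O[C@H]1C=C(C)[C@@H](O[Si](C)(C)C(C)(C)C)C[C@@]2(C)CC[C@@](O)(C(C)C)[C@H]12 | intermediate
21 | vanillic acid (4-hydroxy-3-methoxybenzoic acid) | COc1cc(C(=O)O)ccc1O | starting material
22 | tert-butyldimethylsilyl 4-[(tert-butyldimethylsilyl)oxy]-3-methoxybenzoate | COc1cc(C(=O)O[Si](C)(C)C(C)(C)C)ccc1O[Si](C)(C)C(C)(C)C | intermediate
23 | 4-[(tert-butyldimethylsilyl)oxy]-3-methoxybenzoic acid | COc1cc(C(=O)O)ccc1O[Si](C)(C)C(C)(C)C | intermediate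
24 | 4-[(tert-butyldimethylsilyl)oxy]-3-methoxybenzoic 2,4,6-trichlorobenzoic anhydride | COc1cc(C(=O)OC(=O)c2c(Cl)cc(Cl)cc2Cl)ccc1O[Si](C)(C)C(C)(C)C | intermediate
25 | (3R,3aS,4S,7S,8aR)-7-[(tert-butyldimethylsilyl)oxy]-3-hydroxy-6,8a-dimethyl-3-(propan-2-yl)-1,2,3,3a,4,7,8,8a-octahydroazulen-4-yl 4-[(tert-butyldimethylsilyl)oxy]-3-methoxybenzoate | COc1cc(C(=O)O[C@H]2C=C(C)[C@@H](O[Si](C)(C)C(C)(C)C)C[C@@]3(C)CC[C@@](O)(C(C)C)[C@H]23)ccc1O[Si](C)(C)C(C)(C)C | intermediate
26 | (3R,3aS,4S,7S,8aR)-3,7-dihydroxy-6,8a-dimethyl-3-(propan-2-yl)-1,2,3,3a,4,7,8,8a-octahydroazulen-4-yl 4-hydroxy-3-methoxybenzoate | COc1cc(C(=O)O[C@H]2C=C(C)[C@@H](O)C[C@@]3(C)CC[C@@](O)(C(C)C)[C@H]23)ccc1O | target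

**Step count and risks**

Total step count: 17. Longest linear sequence: 16 steps (steps 1–14, 16, 17).

Steps most likely to fail:

Step 7. The hydroxyl direction may be lost, so that osmium adds from the open face opposite to the angular methyl group and the diol ends up trans to the C4 hydroxyl. The fallback sets out from 10 and comes back at 11. Ozonolysis of the C5=C6 bond (O3, CH2Cl2/MeOH, −78 °C; then PPh3) should give the keto aldehyde F1. An intramolecular pinacol coupling with SmI2 (THF, t-BuOH, −78 °C) should then re-form the C5–C6 bond. The samarium-bridged ketyl pair is expected to close the six-membered ring with the two new oxygens cis to each other and, through chelation of the C4 hydroxyl, cis to it, which is triol 11.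

Step 9. The wrong ring bond may migrate (C3 from the C4 carbinol to C5, giving an isobutyryl hydrindane), or the sulfonate may be eliminated instead of the 1,2-shift. The fallback sets out from 9 and comes back at 14. A second chloranil dehydrogenation (t-BuOH, reflux) should give the dienone F2, and isopropyl addition (i-PrMgCl, CeCl3) the dienol F3. OsO4–TMEDA dihydroxylation of the hydroxyl-bearing double bond should give the ene-triol F4, and mesylation the mesylate F5. In F5 the C6 carbinol is allylic, so the shift of C1 creates a conjugated enone directly and is favoured over the shift of C3. Et3Al should then convert F5 into enone 14, and step 10 is not needed.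

Step 12. Singlet oxygen may react by an ene pathway or add from the face of the angular methyl group, or step 11 may give the exocyclic dienol ether, so that oxygen does not reach C9 with the needed configuration. The fallback sets out from 14 and comes back at 18. Oxidation of the γ-methylene group of the enone (pyridinium dichromate, t-BuOOH, Celite, benzene, rt) should give the ene-dione F6. A Corey–Bakshi–Shibata reduction ((R)-2-methyl-CBS-oxazaborolidine, catecholborane, toluene, −78 °C) of the less hindered C9 carbonyl, with the methyl-substituted alkene carbon as the large group, should then give the (7S)-carbinol 18 under reagent control.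

**Further compounds**

F1 | step 7 | (2R)-4-[(1S,4S)-1,4-dimethyl-2-oxocyclohexyl]-2-hydroxy-2-(propan-2-yl)butanal | O=C[C@](O)(C(C)C)CC[C@]1(C)CC[C@H](C)CC1=O
F2 | step 9 | (4aS)-4a,7-dimethyl-4,4a,5,6-tetrahydronaphthalen-2(3H)-one | C[C@]12CCC(=O)C=C1C=C(C)CC2
F3 | step 9 | (2R,4aS)-4a,7-dimethyl-2-(propan-2-yl)-2,3,4,4a,5,6-hexahydronaphthalen-2-ol | C[C@]12CC[C@@](O)(C(C)C)C=C1C=C(C)CC2
F4 | step 9 | (1S,2R,4aS,8aR)-4a,7-dimethyl-2-(propan-2-yl)-1,2,3,4,4a,5,6,8a-octahydronaphthalene-1,2,8a-triol | C[C@]12CC[C@@](O)(C(C)C)[C@H](O)[C@@]1(O)C=C(C)CC2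
F5 | step 9 | (1S,2R,4aS,8aR)-2,8a-dihydroxy-4a,7-dimethyl-2-(propan-2-yl)-1,2,3,4,4a,5,6,8a-octahydronaphthalen-1-yl methanesulfonate | C[C@]12CC[C@@](O)(C(C)C)[C@H](OS(C)(=O)=O)[C@@]1(O)C=C(C)CC2
F6 | step 12 | (3R,3aR,8aR)-3-hydroxy-6,8a-dimethyl-3-(propan-2-yl)-2,3,3a,8-tetrahydroazulene-4,7(1H,8aH)-dione | O=C1C=C(C)C(=O)C[C@@]2(C)CC[C@@](O)(C(C)C)[C@H]12
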